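**Retrosynthetic overview**

Locants are the heavy atoms of the target counted along its SMILES: rings A (C4, C5, C6, C7, C13) and B (C6, C7, C13, C14, C15) form the bicyclo[2.2.1]heptane, ring C is C7, C8, C9, C11, C12, C13, and ring D is C8, C9, C17, C19, C20, C21.
Enabling feature: C8 sits on the one-carbon bridge C7 syn to the C14–C15 bridge, whose C15 carries an exo hydroxyl. This is the 7-syn/2-exo pattern left by exo electrophilic attack on a bicyclo[2.2.1]hept-2-ene followed by a 1,2-shift; C8 is also alpha to C21, so a C21 ketone can present C8 as a carbenoid.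
Key disconnection, C7–C8 (ring C, closed last, one flask): the carbenoid from diazo ketone 23 adds across C6=C7 to give a temporary cyclopropane C6–C7–C8, then acid cleaves C8–C6, C5 shifts from C15 to C6 and acetate enters C15.
23 comes from the bicyclic iodide 13 and the ring-D vinylogous ester 17 (Stork–Danheiser union at C9–C11), then anti cuprate methylation at C9 and diazo transfer at C8; 13 comes from a catalytic asymmetric Diels–Alder reaction of a 2-silyloxycyclopentadiene with methyl vinyl ketone.
Ring order: cyclopentenone (bought), then the bicyclo[2.2.1]heptene (step 2); ring D is bought as a cyclohexenone; ring C last (step 16), the bicycle being re-seated into rings A and B in the same operation; end game is bromide at C17 with inversion and MeMgBr at C21.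

Key step: step 16

Assumption 1: the (S)-configured oxazaborolidinium catalyst is taken to give the enantiomer of 6 drawn below; if the sense is opposite, its (R) antipode is used.
Assumption 2: the lipase is taken to hydrolyse the (R)-acetate of 15; with the opposite preference the unreacted (R)-acetate is methanolysed (K2CO3, MeOH) to the same 16.

In the names below, endo means syn to the C2–C3 bridge of the bicyclo[2.2.1]heptane; absolute configurations are those of the SMILES.

**Route**

Step 1
Reactants: 1 3-ethoxycyclopent-2-en-1-one; 2 (1,3-dioxolan-2-ylmethyl)magnesium bromide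
Product: 3 3-(1,3-dioxolan-2-ylmethyl)cyclopent-2-en-1-one
Conditions: THF, 0 °C; then 1 M HCl, 0 °C, 15 min
Reagents that add atoms: none
Why: Stork–Danheiser sequence, in which 1,2-addition of the Grignard reagent to the vinylogous ester and acid-induced loss of ethanol transpose the enone; no stereocentre is formed.

Step 2
Reactants: 3 3-(1,3-dioxolan-2-ylmethyl)cyclopent-2-en-1-one; 4 but-3-en-2-one
Product: 6 1-(1,3-dioxolan-2-ylmethyl)-6-endo-acetyl-3-(tert-butyldimethylsilyloxy)bicyclo[2.2.1]hept-2-ene, via silyl dienol ether 5 (not isolated)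
Conditions: LDA, THF, −78 °C, then TBSOTf; solvent changed to CH2Cl2 below 0 °C; 4, (S)-1-(2-methylphenyl)-3,3-diphenyltetrahydro-1H,3H-pyrrolo[1,2-c][1,3,2]oxazaborole protonated with HNTf2 (20 mol %), −78 °C
Reagents that add atoms: tert-butyldimethylsilyl trifluoromethanesulfonate, CC(C)(C)[Si](C)(C)OS(=O)(=O)C(F)(F)F
Why: Kinetic alpha′-deprotonation and O-silylation give the 2-silyloxycyclopenta-1,3-diene, whose catalytic enantioselective Diels–Alder reaction should follow the ortho/para and endo rules, so the acetyl carbon bonds to the substituted bridgehead, the acetyl group lies syn to the enol-ether bridge, and the catalyst sets both bridgeheads and the acetyl-bearing carbon at once.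

Step 3
Reactants: 6 Diels–Alder adduct
Product: 7 4-(1,3-dioxolan-2-ylmethyl)-5-endo-(prop-1-en-2-yl)bicyclo[2.2.1]heptan-2-one
Conditions: Ph3PCH3Br, KOtBu, THF, −78 → 0 °C; then 1 M HCl, THF, 0 °C
Reagents that add atoms: methyltriphenylphosphonium bromide, C[P+](c1ccccc1)(c1ccccc1)c1ccccc1.[Br-]
Why: Wittig methylenation of the methyl ketone (the enol silane is inert) followed by mild hydrolysis of the silyl enol ether; the endo stereocentre stops being epimerisable once the ketone is olefinated and no new stereocentre forms.

Step 4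
Reactants: 7 isopropenyl ketone
Product: 8 4-(1,3-dioxolan-2-ylmethyl)-5-endo-isopropylbicyclo[2.2.1]heptan-2-one
Conditions: H2 (1 atm), Pd/C (10% palladium metal on carbon), EtOAc, 23 °C
Reagents that add atoms: none
Why: Heterogeneous catalytic hydrogenation of the 1,1-disubstituted alkene, done while the future ring alkene is still a ketone; no stereocentre is created.

Step 5
Reactants: 8 isopropyl ketone
Product: 9 4-(1,3-dioxolan-2-ylmethyl)-5-endo-isopropylbicyclo[2.2.1]hept-2-en-2-yl trifluoromethanesulfonate
Conditions: KHMDS, THF, −78 °C; PhNTf2, −78 → 0 °C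
Reagents that add atoms: N-phenylbis(trifluoromethanesulfonimide), O=S(=O)(N(c1ccccc1)S(=O)(=O)C(F)(F)F)C(F)(F)F
Why: Enol triflate formation; the ketone can enolise only toward its CH2 neighbour because the other alpha carbon is a bridgehead.

Step 6
Reactants: 9 enol triflate
Product: 10 2-[(6-endo-isopropylbicyclo[2.2.1]hept-2-en-1-yl)methyl]-1,3-dioxolane
Conditions: Pd(OAc)2 (5 mol %), PPh3, Bu3N, HCO2H, DMF, 60 °C
Reagents that add atoms: none
Why: Palladium-catalysed formate reduction of the enol triflate delivers the strained alkene without touching the acetal.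

Step 7
Reactants: 10 alkene acetal
Product: 11 (6-endo-isopropylbicyclo[2.2.1]hept-2-en-1-yl)acetaldehyde
Conditions: 2 M HCl, THF, 23 °C
Reagents that add atoms: water, O
Why: Acid-catalysed acetal hydrolysis; dilute acid at room temperature should leave the bicyclic alkene intact.

Step 8
Reactants: 11 aldehyde
Product: 12 2-(6-endo-isopropylbicyclo[2.2.1]hept-2-en-1-yl)ethanol
Conditions: NaBH4, MeOH, 0 °C
Reagents that add atoms: none
Why: Borohydride reduction of the aldehyde to the primary alcohol.

Step 9
Reactants: 12 primary alcohol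
Product: 13 1-(2-iodoethyl)-6-endo-isopropylbicyclo[2.2.1]hept-2-ene
Conditions: I2, PPh3, imidazole, CH2Cl2, 0 → 23 °C
Reagents that add atoms: iodine, II
Why: Appel-type iodination of a primary alcohol.

Step 10
Reactants: 14 3-ethoxycyclohex-2-en-1-one
Product: 15 racemic 6-acetoxy-3-ethoxycyclohex-2-en-1-one
Conditions: Mn(OAc)3·2H2O, benzene, reflux
Reagents that add atoms: manganese triacetate, CC(=O)[O-].CC(=O)[O-].CC(=O)[O-].[Mn+3]
Why: Mn(OAc)3-mediated alpha′-acetoxylation of an enone at the only saturated carbon next to the carbonyl; the product is racemic.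

Step 11
Reactants: 15 racemic acetate
Product: 16 (R)-3-ethoxy-6-hydroxycyclohex-2-en-1-one
Conditions: lipase from Burkholderia cepacia (Amano PS), pH 7 phosphate buffer–DMSO, 30 °C, stopped near half conversion; unreacted (S)-15 separated
Reagents that add atoms: none
Why: Enzymatic kinetic resolution by enantioselective ester hydrolysis; the enzyme fixes the carbinol carbon that becomes C17.

Step 12
Reactants: 16 (R)-hydroxy enone
Product: 17 (R)-6-(tert-butyldiphenylsilyloxy)-3-ethoxycyclohex-2-en-1-one
Conditions: TBDPSCl, imidazole, DMF, 23 °C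
Reagents that add atoms: tert-butyl(chloro)diphenylsilane, CC(C)(C)[Si](Cl)(c1ccccc1)c1ccccc1
Why: Silylation of the secondary alcohol; the TBDPS group is chosen to survive organolithium, cuprate and the acidic half of step 16.

Step 13
Reactants: 13 bicyclic iodide; 17 silyloxy vinylogous ester
Product: 20 (R)-4-(tert-butyldiphenylsilyloxy)-3-[2-(6-endo-isopropylbicyclo[2.2.1]hept-2-en-1-yl)ethyl]cyclohex-2-en-1-one, via alkyllithium 18 (not isolated), via lithium alkoxide adduct 19 (not isolated)
Conditions: 13, t-BuLi (2.1 equiv), Et2O–pentane, −78 °C; then 17, −78 → 0 °C; then 1 M HCl, 0 °C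
Reagents that add atoms: none
Why: Iodine–lithium exchange followed by Stork–Danheiser 1,2-addition and acidic enone transposition forms the C9–C11 bond and leaves the silyloxy stereocentre untouched.

Step 14
Reactants: 20 enone
Product: 21 trimethylsilyl enol ether (C8=C21–OSiMe3) with the new C9 methyl trans to the C17 silyloxy group
Conditions: Me2CuLi (from MeLi and CuI), TMSCl, THF, −78 → −30 °C; Et3N, pentane work-up
Reagents that add atoms: lithium dimethylcuprate (from MeLi and CuI), [Li+].C[Cu-]C; chlorotrimethylsilane, C[Si](C)(C)Cl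
Why: TMSCl-accelerated cuprate conjugate addition in which the methyl group should enter anti to the adjacent silyloxy group, setting the quaternary centre C9 by 1,2-substrate control, while the enolate is trapped regiospecifically toward C8.

Step 15
Reactants: 21 trimethylsilyl enol ether
Product: 23 2-diazo ketone (diazo at C8; C21 ketone), via trifluoroacetyl ketone 22 (not isolated)
Conditions: MeLi, THF, 0 °C; CF3CO2CH2CF3, −78 °C; then MsN3, Et3N, H2O, MeCN, 23 °C
Reagents that add atoms: methanesulfonyl azide, CS(=O)(=O)N=[N+]=[N-]; 2,2,2-trifluoroethyl trifluoroacetate, O=C(OCC(F)(F)F)C(F)(F)F (its acyl group is carried only by 22)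
Why: Regiospecific regeneration of the enolate, C-trifluoroacetylation and detrifluoroacetylative diazo transfer place the diazo group at C8 without touching any stereocentre.

Step 16
Reactants: 23 diazo ketone
Product: 25 tetracyclic keto acetate (C21 ketone; exo C15 acetate; trans C/D fusion), via spiro cyclopropyl ketone 24 (not isolated)
Conditions: Rh2(OAc)4 (1 mol %), CH2Cl2, 23 °C, slow addition; then AcOH and TfOH (10 mol %) added to the same flask, 0 → 23 °C
Reagents that add atoms: acetic acid, CC(=O)O
Why: Proposed new method: the Rh2(OAc)4-derived carbenoid at C8 (C9 is quaternary, so no 1,2-hydride shift competes) adds to the exo face of the strained C6=C7 bond, and because C8 is tied to the bridgehead C13 through C9–C11–C12 only C7 can become the ring-C partner (six-membered ring closed in the bicyclo[4.1.0] mode of intramolecular cyclopropanation), which leaves the spiro centre C8 a single possible configuration. Acid then protonates the C21 ketone and the cyclopropane bond that is axial on the locked chair of ring D (C8–C6) breaks; the C6 cation is bridged by C5, which migrates from C15 to C6 (a Wagner–Meerwein shift that turns the old bicycle into rings A and B), acetic acid enters C15 from the exo face anti to the migrating carbon, and the enol is protonated axially at C8. The closest known reaction types are intramolecular cyclopropanation of alpha-diazo ketones, acid-induced homoconjugate opening of acyl cyclopropanes and the 7-syn/2-exo outcome of electrophilic additions to bicyclo[2.2.1]hept-2-enes; their union in one flask on a spiro acyl cyclopropane is new. C7 is set by exo attack on the bicycle, C6 by suprafacial migration of C5, C15 by exo capture and C8 by axial protonation trans to the C9 methyl (also the thermodynamic fusion), all relayed from C13 and C9. The step needs cleavage of C8–C6 and not C8–C7 (the latter lies near the nodal plane of the carbonyl and is a ring-C bond) and capture at C15 and not C6 (C6 is flanked by the C8-bearing C7, and an exo acetate or oxygen-bridged species formed there can re-ionise in the acid, so the C15 acetate should accumulate).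

Step 17
Reactants: 25 keto acetate silyl ether
Product: 26 C17 alcohol (axial; trans to the C9 methyl)
Conditions: TBAF, AcOH (1:1), THF, 50 °C
Reagents that add atoms: none
Why: Fluoride desilylation buffered with acetic acid so that the acetate and the C8 stereocentre next to the ketone are not disturbed.

Step 18
Reactants: 26 hydroxy keto acetate
Product: 27 C17 bromide (equatorial; cis to the C9 methyl)
Conditions: CBr4, P(n-C8H17)3, toluene, 70 °C
Reagents that add atoms: carbon tetrabromide, BrC(Br)(Br)Br
Why: Appel bromination with a trialkylphosphine, in which displacement of the axial oxyphosphonium group with inversion should give the equatorial bromide.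

Step 19
Reactants: 27 bromo keto acetate
Product: 28 target, CNP0317598.2
Conditions: MeMgBr (6 equiv), THF, −78 → 23 °C; aqueous NH4Cl
Reagents that add atoms: methylmagnesium bromide, C[Mg]Br
Why: Grignard addition to the C21 ketone from the equatorial side, away from the syn-axial C9 methyl, should give the axial tertiary alcohol, and the excess reagent also cleaves the C15 acetate.

**Compound list**

1 | 3-ethoxycyclopent-2-en-1-one | CCOC1=CC(=O)CC1 | starting material
2 | (1,3-dioxolan-2-ylmethyl)magnesium bromide | Br[Mg]CC1OCCO1 | starting material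
3 | 3-(1,3-dioxolan-2-ylmethyl)cyclopent-2-en-1-one | O=C1CCC(CC2OCCO2)=C1 | intermediate
4 | but-3-en-2-one (methyl vinyl ketone) | CC(=O)C=C | starting material
5 | 2-(tert-butyldimethylsilyloxy)-4-(1,3-dioxolan-2-ylmethyl)cyclopenta-1,3-diene | CC(C)(C)[Si](C)(C)OC1=CCC(CC2OCCO2)=C1 | intermediate
6 | 1-(1,3-dioxolan-2-ylmethyl)-6-endo-acetyl-3-(tert-butyldimethylsilyloxy)bicyclo[2.2.1]hept-2-ene | O1CCOC1C[C@]23C=C(O[Si](C)(C)C(C)(C)C)[C@H](C2)C[C@H]3C(C)=O | intermediate
7 | 4-(1,3-dioxolan-2-ylmethyl)-5-endo-(prop-1-en-2-yl)bicyclo[2.2.1]heptan-2-one | O1CCOC1C[C@]23CC(=O)[C@H](C2)C[C@H]3C(C)=C | intermediate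
8 | 4-(1,3-dioxolan-2-ylmethyl)-5-endo-isopropylbicyclo[2.2.1]heptan-2-one | O1CCOC1C[C@]23CC(=O)[C@H](C2)C[C@H]3C(C)C | intermediate
9 | 4-(1,3-dioxolan-2-ylmethyl)-5-endo-isopropylbicyclo[2.2.1]hept-2-en-2-yl trifluoromethanesulfonate | O1CCOC1C[C@]23C=C(OS(=O)(=O)C(F)(F)F)[C@H](C2)C[C@H]3C(C)C | intermediate
10 | 2-[(6-endo-isopropylbicyclo[2.2.1]hept-2-en-1-yl)methyl]-1,3-dioxolane | O1CCOC1C[C@]23C=C[C@H](C2)C[C@H]3C(C)C | intermediate
11 | (6-endo-isopropylbicyclo[2.2.1]hept-2-en-1-yl)acetaldehyde | O=CC[C@]12C=C[C@H](C1)C[C@H]2C(C)C | intermediate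
12 | 2-(6-endo-isopropylbicyclo[2.2.1]hept-2-en-1-yl)ethanol | OCC[C@]12C=C[C@H](C1)C[C@H]2C(C)C | intermediate
13 | 1-(2-iodoethyl)-6-endo-isopropylbicyclo[2.2.1]hept-2-ene | ICC[C@]12C=C[C@H](C1)C[C@H]2C(C)C | intermediate
14 | 3-ethoxycyclohex-2-en-1-one | CCOC1=CC(=O)CCC1 | starting material
15 | racemic 6-acetoxy-3-ethoxycyclohex-2-en-1-one | CCOC1=CC(=O)C(OC(C)=O)CC1 | intermediate
16 | (R)-3-ethoxy-6-hydroxycyclohex-2-en-1-one | CCOC1=CC(=O)[C@H](O)CC1 | intermediate
17 | (R)-6-(tert-butyldiphenylsilyloxy)-3-ethoxycyclohex-2-en-1-one | CCOC1=CC(=O)[C@H](O[Si](c2ccccc2)(c2ccccc2)C(C)(C)C)CC1 | intermediate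
18 | [2-(6-endo-isopropylbicyclo[2.2.1]hept-2-en-1-yl)ethyl]lithium | [Li]CC[C@]12C=C[C@H](C1)C[C@H]2C(C)C | intermediate
19 | lithium alkoxide of the 1,2-adduct of 18 to 17 (tertiary allylic alkoxide, carbinol centre unassigned) | CCOC1=CC(O[Li])(CC[C@]23C=C[C@H](C2)C[C@H]3C(C)C)[C@H](O[Si](c2ccccc2)(c2ccccc2)C(C)(C)C)CC1 | intermediate
20 | (R)-4-(tert-butyldiphenylsilyloxy)-3-[2-(6-endo-isopropylbicyclo[2.2.1]hept-2-en-1-yl)ethyl]cyclohex-2-en-1-one | O=C1C=C(CC[C@]23C=C[C@H](C2)C[C@H]3C(C)C)[C@H](O[Si](c2ccccc2)(c2ccccc2)C(C)(C)C)CC1 | intermediate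
21 | 4-(tert-butyldiphenylsilyloxy)-3-methyl-3-[2-(6-endo-isopropylbicyclo[2.2.1]hept-2-en-1-yl)ethyl]-1-(trimethylsilyloxy)cyclohex-1-ene, methyl trans to the silyloxy group | C[Si](C)(C)OC1=C[C@](C)(CC[C@]23C=C[C@H](C2)C[C@H]3C(C)C)[C@H](O[Si](c2ccccc2)(c2ccccc2)C(C)(C)C)CC1 | intermediate
22 | 2-trifluoroacetyl derivative of the ring-D ketone (acyl group on C8, configuration there unassigned) | O=C(C1C(=O)CC[C@@H](O[Si](c2ccccc2)(c2ccccc2)C(C)(C)C)[C@@]1(C)CC[C@]23C=C[C@H](C2)C[C@H]3C(C)C)C(F)(F)F | intermediate
23 | 2-diazo-4-(tert-butyldiphenylsilyloxy)-3-methyl-3-[2-(6-endo-isopropylbicyclo[2.2.1]hept-2-en-1-yl)ethyl]cyclohexan-1-one | [N-]=[N+]=C1C(=O)CC[C@@H](O[Si](c2ccccc2)(c2ccccc2)C(C)(C)C)[C@@]1(C)CC[C@]23C=C[C@H](C2)C[C@H]3C(C)C | intermediate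
24 | spiro cyclopropyl ketone: C8 bonded to C7 and C6 on the exo face of the bicycle, ring C closed, C9 syn to the methylene bridge | CC(C)[C@@H]1C[C@@H]2[C@@H]3[C@H]4[C@@]35C(=O)CC[C@@H](O[Si](c6ccccc6)(c6ccccc6)C(C)(C)C)[C@@]5(C)CC[C@@]41C2 | intermediate
25 | tetracyclic keto acetate: target skeleton with C21 ketone, exo C15 acetate, axial C17 OTBDPS, 8-H trans to the C9 methyl | CC(C)[C@@H]1C[C@@H]2[C@H]3[C@H]4[C@](C)(CC[C@@]31C[C@H]2OC(C)=O)[C@H](O[Si](c5ccccc5)(c5ccccc5)C(C)(C)C)CCC4=O | intermediate
26 | C17 axial alcohol of 25 (silyl group removed) | CC(C)[C@@H]1C[C@@H]2[C@H]3[C@H]4[C@](C)(CC[C@@]31C[C@H]2OC(C)=O)[C@H](O)CCC4=O | intermediate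
27 | C17 equatorial bromide with C21 ketone and exo C15 acetate | CC(C)[C@@H]1C[C@@H]2[C@H]3[C@H]4[C@](C)(CC[C@@]31C[C@H]2OC(C)=O)[C@@H](Br)CCC4=O | intermediate
28 | CNP0317598.2 | CC(C)[C@@H]1C[C@@H]2[C@H]3[C@H]4[C@](C)(CC[C@@]31C[C@H]2O)[C@@H](Br)CC[C@@]4(C)O | target

**Step count and risks**

Total step count: 19. Longest linear sequence: 16 steps (steps 1–9, then 13–19).

Steps most likely to fail:

1. Step 16 (proposed new method). The carbenoid may dimerise or insert into C–H bonds instead of cyclopropanating. In the acid stage the cyclopropane may open toward C7, the cation may collapse onto the enol or carbonyl oxygen, or 6,2-hydride shifts may scramble the cation before acetate capture. The fallback uses known reactions and separates bond construction from the skeletal shift. It sets out from 23: Rh2(OAc)4 in CH2Cl2 gives the spiro cyclopropyl ketone 24, which is isolated. Homoconjugate hydrobromination of the acyl cyclopropane (HBr in AcOH, CH2Cl2, −20 °C) should give the rearranged exo C15 bromo ketone F1; any unrearranged C6 bromide ionises to the same cation. Silver-assisted acetolysis of this 2-norbornyl-type bromide (AgOAc, AcOH, 60 °C), with the usual Wagner–Meerwein equilibration and exo capture, returns to the route at 25.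

2. Step 18. Ionisation of the neopentylic oxyphosphonium intermediate may lead to elimination toward C19 or to a 1,2-methyl shift from C9, or the displacement may simply be too slow. The fallback sets out from 26: the alcohol is converted at low temperature into the secondary triflate F2 (Tf2O, pyridine, CH2Cl2, −40 °C), which is displaced with a naked bromide source (Bu4NBr, toluene, 0 → 23 °C) with inversion, returning at 27.

3. Step 2. The silyloxycyclopentadiene may undergo 1,5-hydrogen shifts before cycloaddition, the reaction may stop at the Mukaiyama–Michael stage, or enantioselection with the small dienophile may be poor. The fallback sets out from 3, converted to 5 as before: a Diels–Alder reaction with 3-acryloyloxazolidin-2-one catalysed by Cu(OTf)2 and (R,R)-2,2′-isopropylidenebis(4-tert-butyl-2-oxazoline) (CH2Cl2, −78 °C) should give the endo imide F3. Aminolysis with MeONHMe·HCl and i-PrMgCl (THF, −20 °C) gives the Weinreb amide F4, and MeMgBr (THF, 0 °C) then returns to the route at 6.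

**Further compounds**

F1 | step 16 | exo C15 bromo ketone: target skeleton with C21 ketone, axial C17 OTBDPS | CC(C)[C@@H]1C[C@@H]2[C@H]3[C@H]4[C@](C)(CC[C@@]31C[C@H]2Br)[C@H](O[Si](c5ccccc5)(c5ccccc5)C(C)(C)C)CCC4=O
F2 | step 18 | C17 axial triflate of 26 | CC(C)[C@@H]1C[C@@H]2[C@H]3[C@H]4[C@](C)(CC[C@@]31C[C@H]2OC(C)=O)[C@H](OS(=O)(=O)C(F)(F)F)CCC4=O
F3 | step 2 | 3-{[1-(1,3-dioxolan-2-ylmethyl)-3-(tert-butyldimethylsilyloxy)bicyclo[2.2.1]hept-2-en-6-endo-yl]carbonyl}oxazolidin-2-one | O1CCOC1C[C@]23C=C(O[Si](C)(C)C(C)(C)C)[C@H](C2)C[C@H]3C(=O)N4CCOC4=O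
F4 | step 2 | N-methoxy-N-methyl amide corresponding to F3 | O1CCOC1C[C@]23C=C(O[Si](C)(C)C(C)(C)C)[C@H](C2)C[C@H]3C(=O)N(C)OC
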